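**Strategy.** Ring A (C4a', C5', C6', C7', C8', C8a') is disconnected at C6'–C7' and C5'–C4a'. This benzene ring is fused to the 2H-pyran at C4a'–C8a' and carries oxygen at C5' beside the chroman-bearing C6'. It therefore maps onto a 2,2-dimethylpyrano[4,3-b]pyran-5-one diene and a ring B 4-chromanyl ynol silyl ether. One operation (cycloaddition across the pyrone, then CO2 loss) forms both bonds and delivers the hexasubstituted, correctly oxygenated arene with the chromene in place and the pre-set C4 stereocentre intact. The diene is built de novo with its prenyl group. The alkyne comes from dihydroresveratrol by asymmetric conjugate alkynylation.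

Key step: step 19

Remark: TBS = tert-butyldimethylsilyl, TIPS = triisopropylsilyl, TMS = trimethylsilyl, MOM = methoxymethyl; primed locants belong to the 2H-chromene (ring A), unprimed ones to the chroman (ring B).
Remark: the bisphosphine antipode in step 9 is the one that gives the (S)-adduct; if the sense of induction proves opposite, its enantiomer is used.
Remark: the descriptor at C4 changes from S (the C-silyl alkyne outranks the aryl group) to R (terminal alkyne, ynol ether, final arene) with no change of geometry.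
Remark: dihydroresveratrol is taken as a purchased material (it is also the hydrogenation product of resveratrol).

**Route**

Step 1
Reactants: 1 methyl 3-(4-hydroxyphenyl)propanoate
Product: 2 methyl 3-[4-(TBS-oxy)phenyl]propanoate
Conditions: TBSCl, imidazole, DMF, 25 °C
Reagents that add atoms: tert-butyldimethylsilyl chloride, CC(C)(C)[Si](C)(C)Cl
Why: Imidazole-promoted O-silylation of the phenol gives a fluoride-labile ether that tolerates the bases used later.

Step 2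
Reactants: 3 ethyl acetoacetate; 4 prenyl bromide (1-bromo-3-methylbut-2-ene)
Product: 6 ethyl 7-methyl-3-oxooct-6-enoate, via sodium lithium dianion 5 (not isolated)
Conditions: NaH, THF, 0 °C; n-BuLi, 0 °C; then 4, 0 → 25 °C; 1 M HCl
Reagents that add atoms: none
Why: γ-Alkylation of a β-keto ester dianion: the more basic terminal carbanion is alkylated by the allylic bromide at its CH2 end (SN2).

Step 3
Reactants: 6 ethyl 7-methyl-3-oxooct-6-enoate; 2 methyl 3-[4-(TBS-oxy)phenyl]propanoate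
Product: 8 ethyl 7-[4-(TBS-oxy)phenyl]-4-(3-methylbut-2-en-1-yl)-3,5-dioxoheptanoate, via dilithium dianion 7 (not isolated)
Conditions: 6 (2.2 equiv), LiN(i-Pr)2 (4.4 equiv), THF, 0 °C; then 2 (1 equiv), −78 → 0 °C; AcOH
Reagents that add atoms: none
Why: Claisen-type C-acylation of the γ-carbanion of a β-keto ester dianion by a methyl ester; the excess dianion takes up the proton of the more acidic triketide product.

Step 4
Reactants: 8 ethyl 7-[4-(TBS-oxy)phenyl]-4-(3-methylbut-2-en-1-yl)-3,5-dioxoheptanoate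
Product: 9 6-{2-[4-(TBS-oxy)phenyl]ethyl}-4-hydroxy-5-(3-methylbut-2-en-1-yl)-2H-pyran-2-one
Conditions: DBU (1.5 equiv), toluene, 25 → 60 °C; cold 1 M HCl wash
Reagents that add atoms: none
Why: Base-mediated lactonisation of a 3,5-dioxo ester through the C5 enol oxygen is the standard 4-hydroxy-2-pyrone synthesis and places prenyl at C5 and the arm at C6 without any ring halogenation.

Step 5
Reactants: 9 6-{2-[4-(TBS-oxy)phenyl]ethyl}-4-hydroxy-5-(3-methylbut-2-en-1-yl)-2H-pyran-2-one; 10 3-methylbut-2-enal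
Product: 12 7-{2-[4-(TBS-oxy)phenyl]ethyl}-2,2-dimethyl-8-(3-methylbut-2-en-1-yl)-2H,5H-pyrano[4,3-b]pyran-5-one, via oxatriene 11 (not isolated)
Conditions: ethylenediammonium diacetate (10 mol %), CH2Cl2, 25–40 °C
Reagents that add atoms: none
Why: Knoevenagel condensation at C3 of the 4-hydroxy-2-pyrone followed by oxa-6π electrocyclisation of the 1-oxatriene (formal [3+3] annulation) fuses the 2,2-dimethyl-2H-pyran at the future C4a'–C8a' bond.

Step 6
Reactants: 13 dihydroresveratrol (5-[2-(4-hydroxyphenyl)ethyl]benzene-1,3-diol)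
Product: 14 1,3-bis(MOM-oxy)-5-{2-[4-(MOM-oxy)phenyl]ethyl}benzene
Conditions: NaH, DMF, 0 °C; MOMCl, 0 → 25 °C
Reagents that add atoms: chloromethyl methyl ether, COCCl
Why: O-Alkylation of the three phenoxides installs acetal groups that direct the metalation of step 7.

Step 7
Reactants: 14 1,3-bis(MOM-oxy)-5-{2-[4-(MOM-oxy)phenyl]ethyl}benzene
Product: 16 2,6-bis(MOM-oxy)-4-{2-[4-(MOM-oxy)phenyl]ethyl}benzaldehyde, via aryllithium 15 (not isolated)
Conditions: n-BuLi, TMEDA, THF, 0 °C; DMF, 0 → 25 °C; cold 1 M HCl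
Reagents that add atoms: N,N-dimethylformamide, CN(C)C=O
Why: Directed ortho-metalation: the C–H between the two acetal oxygens is by far the most acidic aryl position, and the aryllithium is formylated by DMF at the carbon that becomes C4a.

Step 8
Reactants: 16 2,6-bis(MOM-oxy)-4-{2-[4-(MOM-oxy)phenyl]ethyl}benzaldehyde; 17 Meldrum's acid (2,2-dimethyl-1,3-dioxane-4,6-dione)
Product: 18 5-[(2,6-bis(MOM-oxy)-4-{2-[4-(MOM-oxy)phenyl]ethyl}phenyl)methylidene]-2,2-dimethyl-1,3-dioxane-4,6-dione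
Conditions: pyrrolidine (10 mol %), AcOH (10 mol %), toluene, 4 Å sieves, 25–50 °C
Reagents that add atoms: none
Why: Knoevenagel condensation with the strongly C–H acidic Meldrum's acid gives a doubly activated acceptor that is still symmetric in its two ortho oxygens.

Step 9
Reactants: 18 the arylidene Meldrum's acid; 19 (trimethylsilyl)acetylene
Product: 20 5-[(1S)-1-(2,6-bis(MOM-oxy)-4-{2-[4-(MOM-oxy)phenyl]ethyl}phenyl)-3-(trimethylsilyl)prop-2-yn-1-yl]-2,2-dimethyl-1,3-dioxane-4,6-dione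
Conditions: [Rh(OAc)(C2H4)2]2 (2.5 mol %), 3,5-Xyl-MeO-BIPHEP (6 mol %, antipode as in the remark), 1,4-dioxane, 25–40 °C
Reagents that add atoms: none
Why: Rhodium-catalysed asymmetric conjugate alkynylation of an arylidene Meldrum's acid by a silylacetylene; the chiral bisphosphine on the alkynylrhodium species selects one enantiotopic face of the alkylidene and so sets the future C4.

Step 10
Reactants: 20 the (S)-alkynyl Meldrum's acid adduct
Product: 21 (3S)-3-(2,6-bis(MOM-oxy)-4-{2-[4-(MOM-oxy)phenyl]ethyl}phenyl)-5-(trimethylsilyl)pent-4-ynoic acid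
Conditions: DMF/H2O (10:1), 100 °C
Reagents that add atoms: water, O
Why: Neutral hydrolysis of the Meldrum's acid ring and decarboxylation of the malonic acid leave the acetals, the silylalkyne and the stereocentre (not alpha to the carboxyl) untouched.

Step 11
Reactants: 21 the (3S)-pentynoic acid
Product: 23 (4S)-5-hydroxy-7-[2-(4-hydroxyphenyl)ethyl]-4-[(trimethylsilyl)ethynyl]chroman-2-one, via triphenol methyl ester 22 (not isolated)
Conditions: HCl, MeOH/THF, 50 °C; evaporate; TsOH·H2O (5 mol %), toluene, 90 °C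
Reagents that add atoms: none
Why: Acidic methanolysis removes the three acetals (formaldehyde trapped as dimethoxymethane) with Fischer esterification, and acid-catalysed lactonisation onto either of the two equivalent ortho phenols gives one dihydrocoumarin, so no regiochemical question arises.

Step 12
Reactants: 23 the dihydroxy dihydrocoumarin
Product: 24 (4S)-5-(TBS-oxy)-7-{2-[4-(TBS-oxy)phenyl]ethyl}-4-[(trimethylsilyl)ethynyl]chroman-2-one
Conditions: TBSOTf, 2,6-lutidine, CH2Cl2, 0 °C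
Reagents that add atoms: tert-butyldimethylsilyl trifluoromethanesulfonate, CC(C)(C)[Si](C)(C)OS(=O)(=O)C(F)(F)F
Why: Silylation of both phenols with a silyl triflate and a hindered, non-nucleophilic base avoids opening of the aryl lactone.

Step 13
Reactants: 24 the bis-TBS dihydrocoumarin
Product: 25 (4S)-8-bromo-5-(TBS-oxy)-7-{2-[4-(TBS-oxy)phenyl]ethyl}-4-[(trimethylsilyl)ethynyl]chroman-2-one
Conditions: NBS (1.05 equiv), DMF, 0 → 25 °C, dark
Reagents that add atoms: N-bromosuccinimide, O=C1CCC(=O)N1Br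
Why: Electrophilic aromatic bromination: while O1 is acylated the C5 silyloxy group is the dominant donor and directs to its para position C8, whereas C6 and the ortho positions of the other ring are flanked by bulky silyl ethers.

Step 14
Reactants: 25 the 8-bromo dihydrocoumarin
Product: 26 2-bromo-5-(TBS-oxy)-3-{2-[4-(TBS-oxy)phenyl]ethyl}-6-[(3S)-5-hydroxy-5-methyl-1-(trimethylsilyl)hex-1-yn-3-yl]phenol
Conditions: MeMgBr (4 equiv), THF, 0 → 25 °C; cold 1 M HCl
Reagents that add atoms: methylmagnesium bromide, C[Mg]Br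
Why: Double Grignard addition to the aryl lactone gives the tertiary carbinol and frees the phenol that was O1; aryl bromide, silyl ethers and silylalkyne are inert to MeMgBr.

Step 15
Reactants: 26 the bromophenol tertiary alcohol
Product: 27 (4S)-8-bromo-5-(TBS-oxy)-7-{2-[4-(TBS-oxy)phenyl]ethyl}-2,2-dimethyl-4-[(trimethylsilyl)ethynyl]chromane
Conditions: TsOH·H2O (10 mol %), toluene, 60 °C
Reagents that add atoms: none
Why: Acid-catalysed cyclodehydration: the tertiary cation is trapped by the adjacent phenol in a six-ring closure, a standard 2,2-dimethylchroman synthesis made safe here by carrying bromine, not prenyl, at C8.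

Step 16
Reactants: 27 the 8-bromochroman; 4 prenyl bromide
Product: 29 (4S)-5-(TBS-oxy)-7-{2-[4-(TBS-oxy)phenyl]ethyl}-2,2-dimethyl-8-(3-methylbut-2-en-1-yl)-4-[(trimethylsilyl)ethynyl]chromane, via prenylzinc bromide 28 (not isolated)
Conditions: 4, Zn dust, LiCl, THF, 25 °C; then 27, Pd(OAc)2 (2 mol %), CPhos (4 mol %), THF, 25–40 °C
Reagents that add atoms: none
Why: Negishi cross-coupling of an allylzinc halide under Pd/CPhos catalysis is linear-selective, so the prenyl group is attached through its CH2 terminus at the position fixed by the bromine.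

Step 17
Reactants: 29 the TMS-alkyne
Product: 30 (4R)-4-ethynyl-5-(TBS-oxy)-7-{2-[4-(TBS-oxy)phenyl]ethyl}-2,2-dimethyl-8-(3-methylbut-2-en-1-yl)chromane
Conditions: AgNO3 (10 mol %), MeOH/CH2Cl2/H2O, 25 °C
Reagents that add atoms: none
Why: Silver-catalysed protodesilylation cleaves the C(sp)–SiMe3 bond selectively in the presence of aryl silyl ethers and alkenes.

Step 18
Reactants: 30 the terminal alkyne
Product: 33 (4R)-5-(TBS-oxy)-7-{2-[4-(TBS-oxy)phenyl]ethyl}-2,2-dimethyl-8-(3-methylbut-2-en-1-yl)-4-[(TIPS-oxy)ethynyl]chromane, via lithium acetylide 31 (not isolated), via lithium ynolate 32 (not isolated)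
Conditions: LiN(SiMe3)2, THF, −78 °C; t-BuOOLi (from t-BuOOH and LiN(SiMe3)2), −78 → 0 °C; TIPSOTf, −78 → 0 °C
Reagents that add atoms: tert-butyl hydroperoxide, CC(C)(C)OO; triisopropylsilyl trifluoromethanesulfonate, CC(C)[Si](OS(=O)(=O)C(F)(F)F)(C(C)C)C(C)C
Why: Oxidation of the lithium acetylide by lithium tert-butyl peroxide gives the ynolate, which the bulky silyl triflate traps on oxygen; the amide base is too weak to deprotonate the benzylic, propargylic C4–H.

Step 19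
Reactants: 12 the pyranopyrone diene; 33 the ring B ynol silyl ether
Product: 35 (4R)-5-(TBS-oxy)-7-{2-[4-(TBS-oxy)phenyl]ethyl}-2,2-dimethyl-8-(3-methylbut-2-en-1-yl)-4-[7-{2-[4-(TBS-oxy)phenyl]ethyl}-2,2-dimethyl-8-(3-methylbut-2-en-1-yl)-5-(TIPS-oxy)-2H-chromen-6-yl]chromane, via bridged lactone cycloadduct 34 (not isolated)
Conditions: AgNTf2 (10 mol %), 4 Å sieves, ClCH2CH2Cl, 25 → 80 °C
Reagents that add atoms: none
Why: Proposed new method: AgNTf2 activates the pair so that the nucleophilic carbon β to the siloxy group of 33 adds to C7 of 12 (1,6-addition to the dienoate) and the dienolate carbon C4a then closes on the silyl ketenium carbon, a stepwise formal [4+2] giving the 2-oxabicyclo[2.2.2]octadienone 34, whose retro-[4+2] loss of CO2 on warming aromatises ring A irreversibly. The closest known reaction types are the thermal Diels–Alder/CO2-extrusion of 2-pyrones with ynamines and alkoxyalkynes and the AgNTf2-catalysed stepwise cycloadditions of siloxyalkynes with enones and 1,2-diazines. The single new ring (ring A) closes by 6-exo-dig attack of C4a on the C=O π bond of the ketenium within the zwitterion, the 2H-pyran staying fused at C4a'–C8a'. No stereocentre is formed, since both bridgeheads of 34 end as aromatic carbons, and C4 of the chroman is not epimerisable under these non-basic conditions. The step needs regioselectivity (chromanyl-bearing carbon to C7, oxygenated carbon to C4a) and chemoselectivity over four-ring closure at C8; matched polarity (nucleophilic β-carbon against the acyloxy-substituted, electrophilic C7; electrophilic ketenium carbon against the enol-ether-like C4a) and the aromatisation driving force secure both. All phenols are silylated, so no proton source diverts the ynol ether to a ketene.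

Step 20
Reactants: 35 the tetrasilyl ether
Product: 36 (4R)-4-{5-hydroxy-7-[2-(4-hydroxyphenyl)ethyl]-2,2-dimethyl-8-(3-methylbut-2-en-1-yl)-2H-chromen-6-yl}-7-[2-(4-hydroxyphenyl)ethyl]-2,2-dimethyl-8-(3-methylbut-2-en-1-yl)chroman-5-ol (CNP0103951.1)
Conditions: TBAF (6 equiv), AcOH (6 equiv), THF, 0 → 25 °C
Reagents that add atoms: none
Why: Fluoride cleaves all four aryl silyl ethers, and the acetic acid buffer protects the electron-rich phenoxides and the chromene from base- or air-induced degradation.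

**Compound list**

1 | methyl 3-(4-hydroxyphenyl)propanoate | COC(=O)CCc1ccc(O)cc1 | starting material
2 | methyl 3-[4-(TBS-oxy)phenyl]propanoate | COC(=O)CCc1ccc(O[Si](C)(C)C(C)(C)C)cc1 | intermediate
3 | ethyl acetoacetate | CCOC(=O)CC(C)=O | starting material
4 | prenyl bromide (1-bromo-3-methylbut-2-ene) | CC(C)=CCBr | starting material
5 | sodium lithium dianion of ethyl acetoacetate | [CH2-]C(=O)[CH-]C(=O)OCC.[Na+].[Li+] | intermediate
6 | ethyl 7-methyl-3-oxooct-6-enoate | CCOC(=O)CC(=O)CCC=C(C)C | intermediate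
7 | dilithium C2,C4-dianion of 6 | CCOC(=O)[CH-]C(=O)[CH-]CC=C(C)C.[Li+].[Li+] | intermediate
8 | ethyl 7-[4-(TBS-oxy)phenyl]-4-(3-methylbut-2-en-1-yl)-3,5-dioxoheptanoate | CCOC(=O)CC(=O)C(CC=C(C)C)C(=O)CCc1ccc(O[Si](C)(C)C(C)(C)C)cc1 | intermediate
9 | 6-{2-[4-(TBS-oxy)phenyl]ethyl}-4-hydroxy-5-(3-methylbut-2-en-1-yl)-2H-pyran-2-one | O=C1C=C(O)C(CC=C(C)C)=C(CCc2ccc(O[Si](C)(C)C(C)(C)C)cc2)O1 | intermediate
10 | 3-methylbut-2-enal | CC(C)=CC=O | starting material
11 | 6-{2-[4-(TBS-oxy)phenyl]ethyl}-5-(3-methylbut-2-en-1-yl)-3-(3-methylbut-2-en-1-ylidene)pyran-2,4-dione (1-oxatriene) | O=C1OC(CCc2ccc(O[Si](C)(C)C(C)(C)C)cc2)=C(CC=C(C)C)C(=O)C1=CC=C(C)C | intermediate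
12 | 7-{2-[4-(TBS-oxy)phenyl]ethyl}-2,2-dimethyl-8-(3-methylbut-2-en-1-yl)-2H,5H-pyrano[4,3-b]pyran-5-one | O=C1OC(CCc2ccc(O[Si](C)(C)C(C)(C)C)cc2)=C(CC=C(C)C)C2=C1C=CC(C)(C)O2 | intermediate
13 | dihydroresveratrol | Oc1ccc(CCc2cc(O)cc(O)c2)cc1 | starting material
14 | 1,3-bis(MOM-oxy)-5-{2-[4-(MOM-oxy)phenyl]ethyl}benzene | COCOc1ccc(CCc2cc(OCOC)cc(OCOC)c2)cc1 | intermediate
15 | 2-lithio derivative of 14 | [Li]c1c(OCOC)cc(CCc2ccc(OCOC)cc2)cc1OCOC | intermediate
16 | 2,6-bis(MOM-oxy)-4-{2-[4-(MOM-oxy)phenyl]ethyl}benzaldehyde | COCOc1ccc(CCc2cc(OCOC)c(C=O)c(OCOC)c2)cc1 | intermediate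
17 | Meldrum's acid | CC1(C)OC(=O)CC(=O)O1 | starting material
18 | 5-[(2,6-bis(MOM-oxy)-4-{2-[4-(MOM-oxy)phenyl]ethyl}phenyl)methylidene]-2,2-dimethyl-1,3-dioxane-4,6-dione | COCOc1ccc(CCc2cc(OCOC)c(C=C3C(=O)OC(C)(C)OC3=O)c(OCOC)c2)cc1 | intermediate
19 | (trimethylsilyl)acetylene | C#C[Si](C)(C)C | starting material
20 | 5-[(1S)-1-(2,6-bis(MOM-oxy)-4-{2-[4-(MOM-oxy)phenyl]ethyl}phenyl)-3-(trimethylsilyl)prop-2-yn-1-yl]-2,2-dimethyl-1,3-dioxane-4,6-dione | C[Si](C)(C)C#C[C@H](c1c(OCOC)cc(CCc2ccc(OCOC)cc2)cc1OCOC)C1C(=O)OC(C)(C)OC1=O | intermediate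
21 | (3S)-3-(2,6-bis(MOM-oxy)-4-{2-[4-(MOM-oxy)phenyl]ethyl}phenyl)-5-(trimethylsilyl)pent-4-ynoic acid | C[Si](C)(C)C#C[C@H](c1c(OCOC)cc(CCc2ccc(OCOC)cc2)cc1OCOC)CC(=O)O | intermediate
22 | methyl (3S)-3-{2,6-dihydroxy-4-[2-(4-hydroxyphenyl)ethyl]phenyl}-5-(trimethylsilyl)pent-4-ynoate | C[Si](C)(C)C#C[C@H](c1c(O)cc(CCc2ccc(O)cc2)cc1O)CC(=O)OC | intermediate
23 | (4S)-5-hydroxy-7-[2-(4-hydroxyphenyl)ethyl]-4-[(trimethylsilyl)ethynyl]chroman-2-one | C[Si](C)(C)C#C[C@H]1CC(=O)Oc2cc(CCc3ccc(O)cc3)cc(O)c21 | intermediate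
24 | (4S)-5-(TBS-oxy)-7-{2-[4-(TBS-oxy)phenyl]ethyl}-4-[(trimethylsilyl)ethynyl]chroman-2-one | C[Si](C)(C)C#C[C@H]1CC(=O)Oc2cc(CCc3ccc(O[Si](C)(C)C(C)(C)C)cc3)cc(O[Si](C)(C)C(C)(C)C)c21 | intermediate
25 | (4S)-8-bromo-5-(TBS-oxy)-7-{2-[4-(TBS-oxy)phenyl]ethyl}-4-[(trimethylsilyl)ethynyl]chroman-2-one | C[Si](C)(C)C#C[C@H]1CC(=O)Oc2c(Br)c(CCc3ccc(O[Si](C)(C)C(C)(C)C)cc3)cc(O[Si](C)(C)C(C)(C)C)c21 | intermediate
26 | 2-bromo-5-(TBS-oxy)-3-{2-[4-(TBS-oxy)phenyl]ethyl}-6-[(3S)-5-hydroxy-5-methyl-1-(trimethylsilyl)hex-1-yn-3-yl]phenol | C[Si](C)(C)C#C[C@H](c1c(O)c(Br)c(CCc2ccc(O[Si](C)(C)C(C)(C)C)cc2)cc1O[Si](C)(C)C(C)(C)C)CC(C)(C)O | intermediate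
27 | (4S)-8-bromo-5-(TBS-oxy)-7-{2-[4-(TBS-oxy)phenyl]ethyl}-2,2-dimethyl-4-[(trimethylsilyl)ethynyl]chromane | C[Si](C)(C)C#C[C@H]1CC(C)(C)Oc2c(Br)c(CCc3ccc(O[Si](C)(C)C(C)(C)C)cc3)cc(O[Si](C)(C)C(C)(C)C)c21 | intermediate
28 | prenylzinc bromide | CC(C)=CC[Zn]Br | intermediate
29 | (4S)-5-(TBS-oxy)-7-{2-[4-(TBS-oxy)phenyl]ethyl}-2,2-dimethyl-8-(3-methylbut-2-en-1-yl)-4-[(trimethylsilyl)ethynyl]chromane | C[Si](C)(C)C#C[C@H]1CC(C)(C)Oc2c(CC=C(C)C)c(CCc3ccc(O[Si](C)(C)C(C)(C)C)cc3)cc(O[Si](C)(C)C(C)(C)C)c21 | intermediate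
30 | (4R)-4-ethynyl-5-(TBS-oxy)-7-{2-[4-(TBS-oxy)phenyl]ethyl}-2,2-dimethyl-8-(3-methylbut-2-en-1-yl)chromane | C#C[C@H]1CC(C)(C)Oc2c(CC=C(C)C)c(CCc3ccc(O[Si](C)(C)C(C)(C)C)cc3)cc(O[Si](C)(C)C(C)(C)C)c21 | intermediate
31 | lithium acetylide of 30 | [Li]C#C[C@H]1CC(C)(C)Oc2c(CC=C(C)C)c(CCc3ccc(O[Si](C)(C)C(C)(C)C)cc3)cc(O[Si](C)(C)C(C)(C)C)c21 | intermediate
32 | lithium ynolate from 31 | [Li]OC#C[C@H]1CC(C)(C)Oc2c(CC=C(C)C)c(CCc3ccc(O[Si](C)(C)C(C)(C)C)cc3)cc(O[Si](C)(C)C(C)(C)C)c21 | intermediate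
33 | (4R)-5-(TBS-oxy)-7-{2-[4-(TBS-oxy)phenyl]ethyl}-2,2-dimethyl-8-(3-methylbut-2-en-1-yl)-4-[(TIPS-oxy)ethynyl]chromane | CC(C)[Si](C(C)C)(C(C)C)OC#C[C@H]1CC(C)(C)Oc2c(CC=C(C)C)c(CCc3ccc(O[Si](C)(C)C(C)(C)C)cc3)cc(O[Si](C)(C)C(C)(C)C)c21 | intermediate
34 | 2-oxabicyclo[2.2.2]octa-5,7-dien-3-one cycloadduct of 12 and 33 (bridgeheads are C4a and C7 of 12; either bridgehead diastereomer; chroman C4 as in 33) | O=C1OC2(CCc3ccc(O[Si](C)(C)C(C)(C)C)cc3)C(CC=C(C)C)=C3OC(C)(C)C=CC31C(O[Si](C(C)C)(C(C)C)C(C)C)=C2[C@H]1CC(C)(C)Oc2c(CC=C(C)C)c(CCc3ccc(O[Si](C)(C)C(C)(C)C)cc3)cc(O[Si](C)(C)C(C)(C)C)c21 | intermediate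
35 | (4R)-5-(TBS-oxy)-7-{2-[4-(TBS-oxy)phenyl]ethyl}-2,2-dimethyl-8-(3-methylbut-2-en-1-yl)-4-[7-{2-[4-(TBS-oxy)phenyl]ethyl}-2,2-dimethyl-8-(3-methylbut-2-en-1-yl)-5-(TIPS-oxy)-2H-chromen-6-yl]chromane | CC(C)=CCc1c(CCc2ccc(O[Si](C)(C)C(C)(C)C)cc2)c([C@H]2CC(C)(C)Oc3c(CC=C(C)C)c(CCc4ccc(O[Si](C)(C)C(C)(C)C)cc4)cc(O[Si](C)(C)C(C)(C)C)c32)c(O[Si](C(C)C)(C(C)C)C(C)C)c2c1OC(C)(C)C=C2 | intermediate
36 | (4R)-4-{5-hydroxy-7-[2-(4-hydroxyphenyl)ethyl]-2,2-dimethyl-8-(3-methylbut-2-en-1-yl)-2H-chromen-6-yl}-7-[2-(4-hydroxyphenyl)ethyl]-2,2-dimethyl-8-(3-methylbut-2-en-1-yl)chroman-5-ol | CC(C)=CCc1c(CCc2ccc(O)cc2)c([C@H]2CC(C)(C)Oc3c(CC=C(C)C)c(CCc4ccc(O)cc4)cc(O)c32)c(O)c2c1OC(C)(C)C=C2 | target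

**Step count and risks**

Total step count: 20. Longest linear sequence: 15 steps (steps 6–18, then 19 and 20).

Steps most likely to fail:

1. Step 19. The ynol silyl ether may be consumed by silver-induced self-reaction or hydrolysis before it engages the tetrasubstituted, donor-substituted diene, or the first C–C bond may form without ring closure. The fallback uses known chemistry, sets out from 16 and rejoins the route at 36; it abandons the cycloaddition and uses the fact that the target is the hydroarylation dimer of one chromene.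
   - HCl in MeOH frees 2,6-dihydroxy-4-[2-(4-hydroxyphenyl)ethyl]benzaldehyde F1.
   - Wittig reaction with Ph3P=CHCO2Et in N,N-diethylaniline at reflux passes through the hydroxycinnamate F2 and lactonises to the coumarin F3.
   - TBSOTf gives the bis-silyl ether F4.
   - NBS brominates C8 (para to the silyloxy group, the lactone oxygen being a poor donor) to give the bromocoumarin F5.
   - MeMgBr adds twice to the lactone carbonyl to give the (Z)-allylic tertiary alcohol F6, which closes with acid to the 8-bromo-2,2-dimethyl-2H-chromene F7.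
   - The Negishi coupling of step 16 (with 28) gives the prenylchromene F8, and TBAF gives the free monomer F9.
   - A Brønsted acid (TFA, CH2Cl2, low temperature) protonates C3 of one molecule, and C6 of a second traps the C4 cation (Friedel–Crafts hydroarylation) to give the racemic dimer F10.
   - Chromatography on a chiral stationary phase resolves F10 to 36.

2. Step 9. Face discrimination may be poor, or insertion may fail, at the doubly ortho-substituted, twisted arylidene. The fallback sets out from 18 and rejoins at 21.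
   - (Trimethylsilyl)ethynylmagnesium bromide (from 19 and EtMgBr) adds 1,4 to 18 to give the racemic adduct F11.
   - The conditions of step 10 give the racemic acid F12.
   - Crystallisation with the antipode of 1-phenylethylamine that leads to the (3S)-acid gives the diastereomerically pure salt F13, and acidification returns 21.

3. Step 3. Proton transfer from the enolisable ester to the hindered γ-carbanion may outrun C-acylation and return both partners. The fallback sets out from 2 and rejoins at 8.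
   - i-Bu2AlH at −78 °C reduces 2 to 3-[4-(TBS-oxy)phenyl]propanal F14.
   - Aldol addition of dianion 7 to this aldehyde gives the β-hydroxy ketone F15.
   - Dess–Martin periodinane oxidises F15 to 8.

Further compounds
F1 | step 19 | 2,6-dihydroxy-4-[2-(4-hydroxyphenyl)ethyl]benzaldehyde | O=Cc1c(O)cc(CCc2ccc(O)cc2)cc1O
F2 | step 19 | ethyl (E)-3-{2,6-dihydroxy-4-[2-(4-hydroxyphenyl)ethyl]phenyl}prop-2-enoate | CCOC(=O)/C=C/c1c(O)cc(CCc2ccc(O)cc2)cc1O
F3 | step 19 | 5-hydroxy-7-[2-(4-hydroxyphenyl)ethyl]-2H-chromen-2-one | O=C1C=Cc2c(O)cc(CCc3ccc(O)cc3)cc2O1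
F4 | step 19 | 5-(TBS-oxy)-7-{2-[4-(TBS-oxy)phenyl]ethyl}-2H-chromen-2-one | O=C1C=Cc2c(O[Si](C)(C)C(C)(C)C)cc(CCc3ccc(O[Si](C)(C)C(C)(C)C)cc3)cc2O1
F5 | step 19 | 8-bromo-5-(TBS-oxy)-7-{2-[4-(TBS-oxy)phenyl]ethyl}-2H-chromen-2-one | O=C1C=Cc2c(O[Si](C)(C)C(C)(C)C)cc(CCc3ccc(O[Si](C)(C)C(C)(C)C)cc3)c(Br)c2O1
F6 | step 19 | 2-bromo-5-(TBS-oxy)-3-{2-[4-(TBS-oxy)phenyl]ethyl}-6-[(Z)-3-hydroxy-3-methylbut-1-en-1-yl]phenol | CC(C)(O)/C=C\c1c(O[Si](C)(C)C(C)(C)C)cc(CCc2ccc(O[Si](C)(C)C(C)(C)C)cc2)c(Br)c1O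
F7 | step 19 | 8-bromo-5-(TBS-oxy)-7-{2-[4-(TBS-oxy)phenyl]ethyl}-2,2-dimethyl-2H-chromene | CC1(C)C=Cc2c(O[Si](C)(C)C(C)(C)C)cc(CCc3ccc(O[Si](C)(C)C(C)(C)C)cc3)c(Br)c2O1
F8 | step 19 | 5-(TBS-oxy)-7-{2-[4-(TBS-oxy)phenyl]ethyl}-2,2-dimethyl-8-(3-methylbut-2-en-1-yl)-2H-chromene | CC(C)=CCc1c(CCc2ccc(O[Si](C)(C)C(C)(C)C)cc2)cc(O[Si](C)(C)C(C)(C)C)c2c1OC(C)(C)C=C2
F9 | step 19 | 7-[2-(4-hydroxyphenyl)ethyl]-2,2-dimethyl-8-(3-methylbut-2-en-1-yl)-2H-chromen-5-ol | CC(C)=CCc1c(CCc2ccc(O)cc2)cc(O)c2c1OC(C)(C)C=C2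
F10 | step 19 | racemic 36 | CC(C)=CCc1c(CCc2ccc(O)cc2)c(C2CC(C)(C)Oc3c(CC=C(C)C)c(CCc4ccc(O)cc4)cc(O)c32)c(O)c2c1OC(C)(C)C=C2
F11 | step 9 | racemic 20 | C[Si](C)(C)C#CC(c1c(OCOC)cc(CCc2ccc(OCOC)cc2)cc1OCOC)C1C(=O)OC(C)(C)OC1=O
F12 | step 9 | racemic 21 | C[Si](C)(C)C#CC(c1c(OCOC)cc(CCc2ccc(OCOC)cc2)cc1OCOC)CC(=O)O
F13 | step 9 | 1-phenylethylammonium salt of 21 (amine stereochemistry not shown) | C[Si](C)(C)C#C[C@H](c1c(OCOC)cc(CCc2ccc(OCOC)cc2)cc1OCOC)CC(=O)[O-].CC([NH3+])c1ccccc1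
F14 | step 3 | 3-[4-(TBS-oxy)phenyl]propanal | O=CCCc1ccc(O[Si](C)(C)C(C)(C)C)cc1
F15 | step 3 | ethyl 7-[4-(TBS-oxy)phenyl]-5-hydroxy-4-(3-methylbut-2-en-1-yl)-3-oxoheptanoate (diastereomer mixture) | CCOC(=O)CC(=O)C(CC=C(C)C)C(O)CCc1ccc(O[Si](C)(C)C(C)(C)C)cc1
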